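The coumarin lactone of ring B is cut at both bonds to its carbonyl carbon. C2 is a single carbon held between the phenolic oxygen O1 and the alkene carbon C3, so the pyranone equals an (E)-2-hydroxystilbene plus carbon monoxide. One palladium-catalysed oxidative carbonylation forms C2–O1 and C2–C3 and closes ring B. The stilbene carries the future cyclohexenedione as a hydroquinone ring with two different ethers. A methoxymethyl ether beside the prenyl group is removed after carbonylation, so that a chiral iodane can hydroxylate the prenyl-bearing carbon with dearomatization. A triisopropylsilyl ether becomes a silyl enol ether and is unmasked last as the second ketone.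

Key step: step 6

Assumption: the enantiomer of the iodyl reagent used in step 8 is the one that delivers oxygen to the ring face that gives the (R)-carbinol; a first run shows the sense, and either enantiomer is available from the corresponding valinol.
Remark: this reagent is not an article of commerce; it is made separately from 2-iodobenzoic acid and valinol (amide, oxazoline closure, oxidation with dimethyldioxirane), and its preparation is not counted in the steps.
Remark: reagent control of this kind may fall short of a single enantiomer, so the enantiomeric purity of 15 is to be checked and, if needed, raised by recrystallisation.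

Step 1
Reactants: 1 2,5-dibromobenzene-1,4-diol
Product: 2 2,5-dibromo-4-(triisopropylsilyloxy)phenol
Conditions: i-Pr3SiCl (1.0 equiv), imidazole, DMF, 0 °C to rt
Reagents that add atoms: chlorotriisopropylsilane, CC(C)[Si](Cl)(C(C)C)C(C)C
Why: Imidazole-promoted silyl ether formation on one of two equivalent phenols; the outcome is statistical, so the silyl chloride is held at one equivalent and unreacted diol and any bis-ether are separated and recycled.

Step 2
Reactants: 2 2,5-dibromo-4-(triisopropylsilyloxy)phenol
Product: 3 [2,5-dibromo-4-(methoxymethoxy)phenoxy]triisopropylsilane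
Conditions: MeOCH2Cl, i-Pr2NEt, CH2Cl2, 0 °C to rt
Reagents that add atoms: chloromethyl methyl ether, COCCl
Why: O-alkylation of the remaining phenol with the chloromethyl ether under amine base (methoxymethyl ether formation) makes the two oxygens different and installs the chelating group that steers the lithiation of step 3.

Step 3
Reactants: 3 [2,5-dibromo-4-(methoxymethoxy)phenoxy]triisopropylsilane; 4 1-bromo-3-methylbut-2-ene
Product: 6 [2-bromo-4-(methoxymethoxy)-5-(3-methylbut-2-enyl)phenoxy]triisopropylsilane, via aryllithium 5 (not isolated)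
Conditions: n-BuLi (1.05 equiv), THF, –78 °C; then CuBr·SMe2 (10 mol%), 4, –78 °C to 0 °C
Reagents that add atoms: none
Why: Bromine–lithium exchange should go to the bromine beside the lithium-chelating methoxymethoxy group, since the bulky, weakly basic silyl ether neither binds lithium nor stabilises a neighbouring carbanion, and the aryl anion is then allylated at the primary carbon of the prenyl bromide under copper catalysis (SN2 allylation).

Step 4
Reactants: 6 [2-bromo-4-(methoxymethoxy)-5-(3-methylbut-2-enyl)phenoxy]triisopropylsilane; 7 2-ethenyl-4,4,5,5-tetramethyl-1,3,2-dioxaborolane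
Product: 8 [2-ethenyl-4-(methoxymethoxy)-5-(3-methylbut-2-enyl)phenoxy]triisopropylsilane
Conditions: Pd(OAc)2 (3 mol%), SPhos (6 mol%), K3PO4, toluene/H2O, 80 °C
Reagents that add atoms: none
Why: Suzuki–Miyaura vinylation, in which the electron-rich biaryl phosphine promotes oxidative addition at the hindered, electron-rich C–Br bond while the aryl silyl ether, the acetal and the prenyl alkene are inert to aqueous phosphate.

Step 5
Reactants: 8 [2-ethenyl-4-(methoxymethoxy)-5-(3-methylbut-2-enyl)phenoxy]triisopropylsilane; 9 2-iodo-5-methoxyphenol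
Product: 10 5-methoxy-2-[(E)-2-[5-(methoxymethoxy)-4-(3-methylbut-2-enyl)-2-(triisopropylsilyloxy)phenyl]ethenyl]phenol
Conditions: Pd(OAc)2 (5 mol%), P(o-tol)3 (10 mol%), Et3N, DMF, 90 °C
Reagents that add atoms: none
Why: Mizoroki–Heck reaction, in which the arylpalladium species from the iodide adds to the unsubstituted terminus of the styrene and syn beta-hydride elimination gives the (E)-stilbene, while the trisubstituted prenyl alkene is too hindered to insert and the free phenol is tolerated.

Step 6
Reactants: 10 5-methoxy-2-[(E)-2-[5-(methoxymethoxy)-4-(3-methylbut-2-enyl)-2-(triisopropylsilyloxy)phenyl]ethenyl]phenol; 11 carbon monoxide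
Product: 12 7-methoxy-3-[5-(methoxymethoxy)-4-(3-methylbut-2-enyl)-2-(triisopropylsilyloxy)phenyl]chromen-2-one
Conditions: Pd(OAc)2 (10 mol%), 1,4-benzoquinone (2 equiv), CO (5 bar), MeCN, 100 °C
Reagents that add atoms: none
Why: Pd(OAc)2 exchanges acetate for the phenoxide of 10 and palladates the alkenyl C–H on the aryl-bearing alkene carbon, which in the (E)-alkene lies cis to the phenol ring, giving a six-membered oxapalladacycle; CO inserts and reductive elimination joins C2 to O1 and to C3, releasing zerovalent palladium that benzoquinone returns to the divalent state. The closest known reaction type is the palladium-catalysed oxidative cyclocarbonylation of 2-vinylphenols to coumarins. Ring B closes as a six-membered lactone by acyl–oxygen reductive elimination from a seven-membered acylpalladacycle, an endo closure with respect to the alkene, which ends inside the ring as C3=C4. No stereocentre is formed. The step needs selectivity for the stilbene C–H over the prenyl alkene and for carbonylation over Wacker-type closure to a 2-arylbenzofuran: the phenoxide places palladium next to the stilbene only, the (E)-geometry from step 5 puts hydrogen and not aryl at the reacting position, the other ring carries no free hydroxyl, and CO pressure favours insertion over beta-hydride pathways.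

Step 7
Reactants: 12 7-methoxy-3-[5-(methoxymethoxy)-4-(3-methylbut-2-enyl)-2-(triisopropylsilyloxy)phenyl]chromen-2-one
Product: 13 3-[5-hydroxy-4-(3-methylbut-2-enyl)-2-(triisopropylsilyloxy)phenyl]-7-methoxychromen-2-one
Conditions: NaHSO4·SiO2, CH2Cl2, rt
Reagents that add atoms: none
Why: Acid-catalysed acetal hydrolysis (methoxymethyl ether cleavage) on a weakly acidic solid support at room temperature, under which phenolic methoxymethyl ethers are cleaved while the hindered aryl silyl ether, the lactone and the prenyl alkene should stay intact.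

Step 8
Reactants: 13 3-[5-hydroxy-4-(3-methylbut-2-enyl)-2-(triisopropylsilyloxy)phenyl]-7-methoxychromen-2-one
Product: 14 (6R)-6-hydroxy-3-(7-methoxy-2-oxochromen-3-yl)-6-(3-methylbut-2-enyl)-4-(triisopropylsilyloxy)cyclohexa-2,4-dien-1-one
Conditions: 2-(2-iodylphenyl)-4-isopropyl-4,5-dihydro-1,3-oxazole (1.3 equiv) of the handedness that delivers the (R)-carbinol, DME, –20 °C to rt
Reagents that add atoms: 2-(2-iodylphenyl)-4-isopropyl-4,5-dihydro-1,3-oxazole (hand not drawn), O=I(=O)c1ccccc1C1=NC(C(C)C)CO1
Why: Hydroxylative phenol dearomatization by a pentavalent-iodine reagent, in which the phenol binds to iodine and an iodyl oxygen is passed intramolecularly to an ortho carbon, here the electron-richer prenyl-bearing one that is not flanked by the coumarin, and the oxazoline stereocentre next to iodine distinguishes the two ring faces so that the new carbinol carbon should form as (R) under reagent control.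

Step 9
Reactants: 14 (6R)-6-hydroxy-3-(7-methoxy-2-oxochromen-3-yl)-6-(3-methylbut-2-enyl)-4-(triisopropylsilyloxy)cyclohexa-2,4-dien-1-one
Product: 15 (5R)-5-hydroxy-2-(7-methoxy-2-oxochromen-3-yl)-5-(3-methylbut-2-enyl)cyclohex-2-ene-1,4-dione
Conditions: HF·pyridine, pyridine, THF, 0 °C
Reagents that add atoms: none
Why: Fluoride cleaves the silicon–oxygen bond of the silyl enol ether and the freed dienol ketonises by protonation at the ring CH beside the carbinol carbon to give the ene-dione, while pyridine buffering at 0 °C guards the tertiary beta-hydroxyl against elimination and the fully substituted stereocentre is not touched.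

Compound list
1 | 2,5-dibromobenzene-1,4-diol | Oc1cc(Br)c(O)cc1Br | starting material
2 | 2,5-dibromo-4-(triisopropylsilyloxy)phenol | Oc1cc(Br)c(O[Si](C(C)C)(C(C)C)C(C)C)cc1Br | intermediate
3 | [2,5-dibromo-4-(methoxymethoxy)phenoxy]triisopropylsilane | COCOc1cc(Br)c(O[Si](C(C)C)(C(C)C)C(C)C)cc1Br | intermediate
4 | 1-bromo-3-methylbut-2-ene | CC(C)=CCBr | starting material
5 | [4-bromo-2-(methoxymethoxy)-5-(triisopropylsilyloxy)phenyl]lithium | COCOc1cc(Br)c(O[Si](C(C)C)(C(C)C)C(C)C)cc1[Li] | intermediate
6 | [2-bromo-4-(methoxymethoxy)-5-(3-methylbut-2-enyl)phenoxy]triisopropylsilane | COCOc1cc(Br)c(O[Si](C(C)C)(C(C)C)C(C)C)cc1CC=C(C)C | intermediate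
7 | 2-ethenyl-4,4,5,5-tetramethyl-1,3,2-dioxaborolane | C=CB1OC(C)(C)C(C)(C)O1 | starting material
8 | [2-ethenyl-4-(methoxymethoxy)-5-(3-methylbut-2-enyl)phenoxy]triisopropylsilane | COCOc1cc(C=C)c(O[Si](C(C)C)(C(C)C)C(C)C)cc1CC=C(C)C | intermediate
9 | 2-iodo-5-methoxyphenol | COc1ccc(I)c(O)c1 | starting material
10 | 5-methoxy-2-[(E)-2-[5-(methoxymethoxy)-4-(3-methylbut-2-enyl)-2-(triisopropylsilyloxy)phenyl]ethenyl]phenol | COc1ccc(/C=C/c2cc(OCOC)c(CC=C(C)C)cc2O[Si](C(C)C)(C(C)C)C(C)C)c(O)c1 | intermediate
11 | carbon monoxide | [C-]#[O+] | starting material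
12 | 7-methoxy-3-[5-(methoxymethoxy)-4-(3-methylbut-2-enyl)-2-(triisopropylsilyloxy)phenyl]chromen-2-one | COc1ccc2cc(-c3cc(OCOC)c(CC=C(C)C)cc3O[Si](C(C)C)(C(C)C)C(C)C)c(=O)oc2c1 | intermediate
13 | 3-[5-hydroxy-4-(3-methylbut-2-enyl)-2-(triisopropylsilyloxy)phenyl]-7-methoxychromen-2-one | COc1ccc2cc(-c3cc(O)c(CC=C(C)C)cc3O[Si](C(C)C)(C(C)C)C(C)C)c(=O)oc2c1 | intermediate
14 | (6R)-6-hydroxy-3-(7-methoxy-2-oxochromen-3-yl)-6-(3-methylbut-2-enyl)-4-(triisopropylsilyloxy)cyclohexa-2,4-dien-1-one | COc1ccc2cc(C3=CC(=O)[C@@](O)(CC=C(C)C)C=C3O[Si](C(C)C)(C(C)C)C(C)C)c(=O)oc2c1 | intermediate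
15 | (5R)-5-hydroxy-2-(7-methoxy-2-oxochromen-3-yl)-5-(3-methylbut-2-enyl)cyclohex-2-ene-1,4-dione | COc1ccc2cc(C3=CC(=O)[C@@](O)(CC=C(C)C)CC3=O)c(=O)oc2c1 | target

Total step count: 9
Longest linear sequence: 9 steps (1 to 15)

Steps most likely to fail

Step 8. The oxygen transfer may show poor facial selectivity. The iodine-bound phenol may also be oxidised at the para position with loss of silicon, giving the achiral para-quinone, or oxygen may go to the unsubstituted ortho carbon. The fallback secures the stereocentre by resolution and does not cure the last two failure modes. It sets out from 13, which is hydroxylated with achiral 2-iodoxybenzoic acid (stabilised formulation, THF, rt) to racemic 6-hydroxy-3-(7-methoxy-2-oxochromen-3-yl)-6-(3-methylbut-2-enyl)-4-(triisopropylsilyloxy)cyclohexa-2,4-dien-1-one F1. The enantiomers are separated by preparative chromatography on an amylose tris(3,5-dimethylphenylcarbamate) phase. The (6R)-isomer is 14, where the route is rejoined, and (6S)-6-hydroxy-3-(7-methoxy-2-oxochromen-3-yl)-6-(3-methylbut-2-enyl)-4-(triisopropylsilyloxy)cyclohexa-2,4-dien-1-one F2 is set aside.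

Step 6. Attack of the phenoxide on the palladium-bound alkene followed by beta-hydride elimination (closure to a 2-arylbenzofuran), or palladium hydride migration of the prenyl double bond, may outrun CO insertion. The fallback buys the lactone ready-made and forms the aryl–C3 bond instead. It sets out from 6, which is converted by Miyaura borylation (bis(pinacolato)diboron, Pd(dppf)Cl2, KOAc, dioxane, 90 °C) into 2-[5-(methoxymethoxy)-4-(3-methylbut-2-enyl)-2-(triisopropylsilyloxy)phenyl]-4,4,5,5-tetramethyl-1,3,2-dioxaborolane F3. Suzuki–Miyaura coupling of F3 (Pd(OAc)2, SPhos, K3PO4, toluene/H2O, 80 °C) with 3-bromo-7-methoxychromen-2-one F4, made from commercial 7-methoxychromen-2-one with Br2 and NaOAc in AcOH, rejoins the route at 12.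

Step 5. Aryl transfer to the internal alkene carbon (giving a 1,1-diarylethene), reductive loss of iodine from 9, or oligomerisation of the electron-rich styrene may erode the coupling. The fallback brings the (E)-geometry in with a reagent and uses transmetalation instead of carbopalladation. It sets out from 6 and bypasses 8. Suzuki–Miyaura coupling of 6 (Pd(OAc)2, SPhos, K3PO4, toluene/H2O) with an excess of commercial (E)-1,2-bis(4,4,5,5-tetramethyl-1,3,2-dioxaborolan-2-yl)ethene gives 2-[(E)-2-[5-(methoxymethoxy)-4-(3-methylbut-2-enyl)-2-(triisopropylsilyloxy)phenyl]ethenyl]-4,4,5,5-tetramethyl-1,3,2-dioxaborolane F5. A second Suzuki–Miyaura coupling of F5 with 9 under the same catalyst returns to 10.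

Further compounds
F1 | step 8 | racemic 6-hydroxy-3-(7-methoxy-2-oxochromen-3-yl)-6-(3-methylbut-2-enyl)-4-(triisopropylsilyloxy)cyclohexa-2,4-dien-1-one | COc1ccc2cc(C3=CC(=O)C(O)(CC=C(C)C)C=C3O[Si](C(C)C)(C(C)C)C(C)C)c(=O)oc2c1
F2 | step 8 | (6S)-6-hydroxy-3-(7-methoxy-2-oxochromen-3-yl)-6-(3-methylbut-2-enyl)-4-(triisopropylsilyloxy)cyclohexa-2,4-dien-1-one | COc1ccc2cc(C3=CC(=O)[C@](O)(CC=C(C)C)C=C3O[Si](C(C)C)(C(C)C)C(C)C)c(=O)oc2c1
F3 | step 6 | 2-[5-(methoxymethoxy)-4-(3-methylbut-2-enyl)-2-(triisopropylsilyloxy)phenyl]-4,4,5,5-tetramethyl-1,3,2-dioxaborolane | COCOc1cc(B2OC(C)(C)C(C)(C)O2)c(O[Si](C(C)C)(C(C)C)C(C)C)cc1CC=C(C)C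
F4 | step 6 | 3-bromo-7-methoxychromen-2-one | COc1ccc2cc(Br)c(=O)oc2c1
F5 | step 5 | 2-[(E)-2-[5-(methoxymethoxy)-4-(3-methylbut-2-enyl)-2-(triisopropylsilyloxy)phenyl]ethenyl]-4,4,5,5-tetramethyl-1,3,2-dioxaborolane | COCOc1cc(/C=C/B2OC(C)(C)C(C)(C)O2)c(O[Si](C(C)C)(C(C)C)C(C)C)cc1CC=C(C)C
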